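The route rests on opening ring B, the ten-membered carbocycle C1–C10, at its diene C3=C4–C5(=C16). A Z ring alkene conjugated to an exocyclic methylene is the retron of an endo-mode ring-closing enyne metathesis, and the key step exploits this motif. Its precursor is a seco compound with ring A (cyclohexene) and ring C (γ-lactone) complete and every stereocentre, acetate and chloride in place. C2 carries a vinyl group, C6 an ethynyl group, and C16 is absent. Under ethylene, one operation adds C16, builds the diene, sets the Z geometry and closes ring B. Ring A comes from an asymmetric Diels–Alder reaction, and ring C from an aldol union and a chloropropargylation.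

Key step: step 20

Numbering: briarane numbering is used. Ring A = C1, C10–C14. Ring B = C1–C10. Ring C = C7, C8, C17, C19, O. C15 is the methyl on C1, C16 the exocyclic methylene, C18 the methyl on C17, and C20 the CH2Cl carbon.

Assumption: the sense of induction in step 2 is taken from the accepted formyl C–H···O pre-transition-state model for 2-substituted enals; both antipodes of the catalyst precursor are catalogue items.

Step 1
Reactants: 1 methyl vinyl ketone
Product: 2 2-(triisopropylsilyloxy)buta-1,3-diene
Conditions: iPr3SiOTf, Et3N, Et2O, 0 °C to rt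
Reagents that add atoms: triisopropylsilyl triflate, CC(C)[Si](OS(=O)(=O)C(F)(F)F)(C(C)C)C(C)C
Why: Amine-mediated O-silylation of the enone (silyl enol ether formation) should give the 2-silyloxydiene, whose bulky silyl group survives the acidic catalyst of the next step.

Step 2
Reactants: 2 2-(triisopropylsilyloxy)buta-1,3-diene; 3 ethyl (E)-3-formylbut-2-enoate
Product: 4 Diels–Alder adduct ethyl (1S,6S)-6-formyl-6-methyl-3-(triisopropylsilyloxy)cyclohex-3-ene-1-carboxylate
Conditions: (R)-3,3-diphenyl-1-(o-tolyl)tetrahydro-1H,3H-pyrrolo[1,2-c][1,3,2]oxazaborole (20 mol %), (CF3SO2)2NH (20 mol %), CH2Cl2, −78 °C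
Reagents that add atoms: none
Why: Catalytic enantioselective Diels–Alder reaction: the oxazaborolidinium cation binds the formyl group of 3, the nucleophilic CH2 terminus next to the silyloxy carbon attacks C10 (para rule), the E geometry of 3 is carried into the trans C2/C9 relationship, and shielding of one enal face by the catalyst phenyl group should set C1 and C10 together.

Step 3
Reactants: 4 Diels–Alder adduct
Product: 5 (2S)-allylic alcohol ethyl (1S,6S)-6-[(1S)-1-hydroxyprop-2-en-1-yl]-6-methyl-3-(triisopropylsilyloxy)cyclohex-3-ene-1-carboxylate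
Conditions: CH2=CHMgBr, THF, −78 °C; aq NH4Cl
Reagents that add atoms: vinylmagnesium bromide, C=C[Mg]Br
Why: Grignard 1,2-addition, chemoselective for the aldehyde over the ester at low temperature, should follow the Felkin–Anh model (C10 large, C14 medium, methyl small) and so set the 2S carbinol.

Step 4
Reactants: 5 (2S)-allylic alcohol
Product: 6 C2 tert-butyldimethylsilyl ether of 5
Conditions: tBuMe2SiOTf, 2,6-lutidine, CH2Cl2, −78 to 0 °C
Reagents that add atoms: tert-butyldimethylsilyl triflate, CC(C)(C)[Si](C)(C)OS(=O)(=O)C(F)(F)F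
Why: Standard silyl triflate protection masks the C2 alcohol so that it can neither lactonise onto C9 nor direct the later epoxidation to the vinyl group.

Step 5
Reactants: 6 C2 silyl ether ester
Product: 7 C9 aldehyde (CO2Et of 6 reduced to CHO)
Conditions: iBu2AlH, toluene, −78 °C; aq potassium sodium tartrate
Reagents that add atoms: none
Why: Partial ester reduction with iBu2AlH stops at the aldehyde because the hindered aluminium hemiacetal is stable at −78 °C, and no other reducible group is present.

Step 6
Reactants: 8 (R)-4-methyldihydrofuran-2(3H)-one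
Product: 10 (3R,4S)-3-hydroxy-4-methyldihydrofuran-2(3H)-one, via sodium enolate 9 (not isolated)
Conditions: NaN(SiMe3)2, THF, −78 °C; 2-(phenylsulfonyl)-3-phenyloxaziridine; AcOH
Reagents that add atoms: 2-(phenylsulfonyl)-3-phenyloxaziridine, O=S(=O)(N1OC1c1ccccc1)c1ccccc1
Why: Enolate hydroxylation with an N-sulfonyloxaziridine delivers oxygen anti to the C17 methyl group (trans product), although this C8 configuration is erased again in step 8.

Step 7
Reactants: 10 hydroxy lactone
Product: 11 (3R,4S)-4-methyl-3-(triethylsilyloxy)dihydrofuran-2(3H)-one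
Conditions: Et3SiCl, imidazole, CH2Cl2, 0 °C
Reagents that add atoms: chlorotriethylsilane, CC[Si](Cl)(CC)CC
Why: Routine silylation gives a non-chelating O8 protecting group that later supports Felkin–Anh control at C7.

Step 8
Reactants: 7 C9 aldehyde; 11 silyloxy lactone
Product: 14 bis(triethylsilyl) aldol lactone (C8–C9 bond formed), via lithium enolate 12 (not isolated), via lithium aldolate 13 (not isolated)
Conditions: 11, LiN(iPr)2, THF, −78 °C; 7; then Et3SiOTf, −78 to −20 °C
Reagents that add atoms: triethylsilyl triflate, CC[Si](CC)(CC)OS(=O)(=O)C(F)(F)F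
Why: Lithium-enolate aldol addition through a closed Zimmerman–Traxler chair: the aldehyde meets the enolate face anti to the C17 methyl (sets C8), the ring-fixed enolate geometry (OSiEt3 cis and C17 trans to OLi) with C10 equatorial gives the 8,9-syn dioxygen pattern (sets C9), the syn-pentane clash of the axial OSiEt3 group with the Felkin rotamer favours the required anti-Felkin aldehyde face, and silylation in situ blocks the retro-aldol.

Step 9
Reactants: 14 bis(triethylsilyl) aldol lactone
Product: 15 ring A enone (C12 ketone with C13=C14)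
Conditions: Pd(OAc)2 (1.2 equiv), DMSO, 45 °C
Reagents that add atoms: none
Why: Saegusa–Ito oxidation: palladation of the regiodefined C12=C13 silyl enol ether at C13 and β-hydride elimination from C14 should place the C13=C14 alkene where the target has it.

Step 10
Reactants: 15 ring A enone
Product: 16 cross-conjugated dienone with the C11=C20 methylene
Conditions: (CH2O)n, iPr2NH2+ CF3CO2−, THF, reflux
Reagents that add atoms: paraformaldehyde (as formaldehyde), C=O
Why: Mannich condensation with β-elimination in situ (direct α-methylenation) can only occur at C11, the sole enolisable position of the enone, and installs C20.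

Step 11
Reactants: 16 cross-conjugated dienone
Product: 17 (12R)-dienol
Conditions: (S)-1-methyl-3,3-diphenyltetrahydro-1H,3H-pyrrolo[1,2-c][1,3,2]oxazaborole (0.5 equiv), catecholborane, toluene, −78 °C
Reagents that add atoms: none
Why: Corey–Bakshi–Shibata reduction gives 1,2-reduction only, and reagent control (C11 side large, C13 side small) should override the substrate bias and set the 12R (α) alcohol.

Step 12
Reactants: 17 (12R)-dienol
Product: 18 11,20-epoxy alcohol (epoxide oxygen α and cis to the 12-hydroxyl)
Conditions: VO(acac)2 (5 mol %), tBuOOH, CH2Cl2, 0 °C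
Reagents that add atoms: tert-butyl hydroperoxide, CC(C)(C)OO
Why: Vanadium-catalysed hydroxyl-directed epoxidation delivers oxygen syn to the 12α-hydroxyl onto the exposed exocyclic C11=C20 alkene, which is also the face away from the axial C15 methyl, whereas the α face of C13=C14 is screened by the C2 side chain and the vinyl group has no free allylic hydroxyl.

Step 13
Reactants: 18 epoxy alcohol
Product: 19 chlorohydrin diol (11-OH 12-OH 20-Cl)
Conditions: LiCl, AcOH, THF, rt
Reagents that add atoms: lithium chloride, [Li+].[Cl-]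
Why: SN2 opening of the spiro-epoxide by chloride under mild acid assistance occurs at the primary C20 because a cation at C11 is disfavoured by the adjacent C12 oxygen, so the C11 configuration is retained.

Step 14
Reactants: 19 chlorohydrin diol
Product: 20 tetrakis(triethylsilyl) ether
Conditions: Et3SiOTf, 2,6-lutidine, CH2Cl2, 0 °C to rt
Reagents that add atoms: triethylsilyl triflate, CC[Si](CC)(CC)OS(=O)(=O)C(F)(F)F
Why: Silyl triflate protection of both hydroxyls prevents the chlorohydrin from closing back to the epoxide under the basic organometallic steps.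

Step 15
Reactants: 20 tetrakis(triethylsilyl) ether
Product: 21 lactol (C7 hemiacetal as an anomeric mixture)
Conditions: iBu2AlH, CH2Cl2, −78 °C; aq potassium sodium tartrate
Reagents that add atoms: none
Why: Lactone-to-lactol reduction with iBu2AlH unmasks C7 at the aldehyde level, the lactone being the only carbonyl group left.

Step 16
Reactants: 21 lactol; 22 3-chloro-1-(trimethylsilyl)prop-1-yne
Product: 24 anti-chlorohydrin diol (7-OH 19-OH 6-Cl with the silylated alkyne C4≡C5), via allenylzinc bromide 23 (not isolated)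
Conditions: 22 (4 equiv), ZnBr2, LiN(iPr)2, THF, −80 °C; then 21, −80 to −20 °C; aq NH4Cl
Reagents that add atoms: none
Why: Addition of a 3-chloroallenylzinc carbenoid (SE2′ propargylation through a cyclic transition state) to the open hydroxy-aldehyde form of the lactol should give the anti C6-Cl/C7-OH chlorohydrin, and polar Felkin–Anh attack anti to the non-chelating O8 silyl ether past the smaller C17 branch should set 7R and hence 6S.

Step 17
Reactants: 24 anti-chlorohydrin diol
Product: 25 fully protected ring C lactone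
Conditions: TEMPO (2,2,6,6-tetramethylpiperidin-1-oxyl, 20 mol %), PhI(OAc)2, CH2Cl2, rt
Reagents that add atoms: none
Why: Nitroxyl-catalysed oxidative lactonisation oxidises the primary C19 alcohol selectively, and the aldehyde is trapped by the C7 hydroxyl as a lactol and oxidised on, which closes ring C with no change at any stereocentre.

Step 18
Reactants: 25 fully protected ring C lactone
Product: 26 pentaol with terminal alkyne
Conditions: Bu4NF, AcOH, THF, 0 °C to rt
Reagents that add atoms: none
Why: Fluoride-mediated desilylation cleaves all O–Si bonds and the alkynyl C–Si bond in one operation, and the acetic acid buffer ensures that no alkoxide lives long enough to close an epoxide or to translactonise.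

Step 19
Reactants: 26 pentaol
Product: 27 triacetate seco-enyne
Conditions: Ac2O, pyridine, 4-(dimethylamino)pyridine (cat.), CH2Cl2, 0 °C to rt
Reagents that add atoms: acetic anhydride, CC(=O)OC(C)=O
Why: Nucleophile-catalysed acylation discriminates the three secondary alcohols (C2, C9, C12) from the two tertiary ones (C8, C11), which stay free as in the target.

Step 20
Reactants: 27 triacetate seco-enyne
Product: 29 target CNP0435497.1, via triene 28 (not isolated)
Conditions: second-generation Grubbs catalyst (15 mol %), ethylene (1 atm), toluene (1 mM), rt; then argon sparge, 80 °C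
Reagents that add atoms: ethylene, C=C
Why: The ruthenium methylidene formed under ethylene adds to the terminal alkyne C4≡C5, and the resulting vinylcarbene turns over with ethylene to the 2-substituted butadiene 28, in which C16 comes from ethylene; the catalyst then loads on the unhindered C4 vinyl terminus and closes onto the C3 vinyl group with loss of ethylene. The closest known reaction type is the tandem ethylene cross-enyne metathesis/diene–ene ring-closing metathesis, the formal endo mode of macrocyclic ring-closing enyne metathesis. Ring B is the only ring closed, by formation of C3=C4 in the formal ten-endo mode, while the exo mode (a nine-membered 1-vinylcycloalkene) is pre-empted because ethylene consumes the alkyne first. No sp3 stereocentre is created; the Z geometry of C3=C4 is controlled by ring strain in a ten-membered ring clamped by the two trans-fused rings A and C, and the reversibility of metathesis lets the mixture drain to this isomer. The step needs site selectivity among four π systems and cyclisation over oligomerisation: C13=C14 is an unstrained, doubly flanked cyclohexene alkene and C5=C16 is 1,1-disubstituted, so both stay spectators, and high dilution together with the gauche C2/C9 and C6/C9 arrangements fixed by rings A and C favours closure. Acetates, free tertiary alcohols and the allylic, propargylic and primary chlorides are all tolerated by ruthenium carbenes.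

Compound list
1 | methyl vinyl ketone (but-3-en-2-one) | CC(=O)C=C | starting material
2 | 2-(triisopropylsilyloxy)buta-1,3-diene | C=CC(=C)O[Si](C(C)C)(C(C)C)C(C)C | intermediate
3 | ethyl (E)-3-formylbut-2-enoate | CCOC(=O)/C=C(\C)C=O | starting material
4 | Diels–Alder adduct, ethyl (1S,6S)-6-formyl-6-methyl-3-(triisopropylsilyloxy)cyclohex-3-ene-1-carboxylate (C1 and C10 as in 29) | O=C[C@@]1(C)CC=C(O[Si](C(C)C)(C(C)C)C(C)C)C[C@@H]1C(=O)OCC | intermediate
5 | (2S)-allylic alcohol, vinyl carbinol at C2 | C=C[C@H](O)[C@@]1(C)CC=C(O[Si](C(C)C)(C(C)C)C(C)C)C[C@@H]1C(=O)OCC | intermediate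
6 | C2 tert-butyldimethylsilyl ether of 5 | C=C[C@H](O[Si](C)(C)C(C)(C)C)[C@@]1(C)CC=C(O[Si](C(C)C)(C(C)C)C(C)C)C[C@@H]1C(=O)OCC | intermediate
7 | C9 aldehyde | C=C[C@H](O[Si](C)(C)C(C)(C)C)[C@@]1(C)CC=C(O[Si](C(C)C)(C(C)C)C(C)C)C[C@@H]1C=O | intermediate
8 | (R)-4-methyldihydrofuran-2(3H)-one (carries C17) | O=C1C[C@@H](C)CO1 | starting material
9 | sodium enolate of 8 | [Na+].[O-]C1=C[C@@H](C)CO1 | intermediate
10 | (3R,4S)-3-hydroxy-4-methyldihydrofuran-2(3H)-one (trans) | O=C1[C@H](O)[C@@H](C)CO1 | intermediate
11 | (3R,4S)-4-methyl-3-(triethylsilyloxy)dihydrofuran-2(3H)-one | O=C1[C@H](O[Si](CC)(CC)CC)[C@@H](C)CO1 | intermediate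
12 | lithium enolate of 11 | [Li+].[O-]C1=C(O[Si](CC)(CC)CC)[C@@H](C)CO1 | intermediate
13 | lithium aldolate (C9 alkoxide) | C=C[C@H](O[Si](C)(C)C(C)(C)C)[C@@]1(C)CC=C(O[Si](C(C)C)(C(C)C)C(C)C)C[C@@H]1[C@H]([O-])[C@]1(O[Si](CC)(CC)CC)[C@@H](C)COC1=O.[Li+] | intermediate
14 | bis(triethylsilyl) aldol lactone; O8 cis to the C17 methyl, C8 and C9 arranged as in 29; temporary lactone C7(=O)–O–C19 | C=C[C@H](O[Si](C)(C)C(C)(C)C)[C@@]1(C)CC=C(O[Si](C(C)C)(C(C)C)C(C)C)C[C@@H]1[C@H](O[Si](CC)(CC)CC)[C@]1(O[Si](CC)(CC)CC)[C@@H](C)COC1=O | intermediate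
15 | ring A enone (C12=O, C13=C14) | C=C[C@H](O[Si](C)(C)C(C)(C)C)[C@@]1(C)C=CC(=O)C[C@@H]1[C@H](O[Si](CC)(CC)CC)[C@]1(O[Si](CC)(CC)CC)[C@@H](C)COC1=O | intermediate
16 | cross-conjugated dienone with C11=C20 methylene | C=C[C@H](O[Si](C)(C)C(C)(C)C)[C@@]1(C)C=CC(=O)C(=C)[C@@H]1[C@H](O[Si](CC)(CC)CC)[C@]1(O[Si](CC)(CC)CC)[C@@H](C)COC1=O | intermediate
17 | (12R)-dienol | C=C[C@H](O[Si](C)(C)C(C)(C)C)[C@@]1(C)C=C[C@@H](O)C(=C)[C@@H]1[C@H](O[Si](CC)(CC)CC)[C@]1(O[Si](CC)(CC)CC)[C@@H](C)COC1=O | intermediate
18 | 11,20-epoxy alcohol, epoxide oxygen cis to 12-OH | C=C[C@H](O[Si](C)(C)C(C)(C)C)[C@@]1(C)C=C[C@@H](O)[C@]2(CO2)[C@@H]1[C@H](O[Si](CC)(CC)CC)[C@]1(O[Si](CC)(CC)CC)[C@@H](C)COC1=O | intermediate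
19 | chlorohydrin diol (C11 and C12 as in 29) | C=C[C@H](O[Si](C)(C)C(C)(C)C)[C@@]1(C)C=C[C@@H](O)[C@](O)(CCl)[C@@H]1[C@H](O[Si](CC)(CC)CC)[C@]1(O[Si](CC)(CC)CC)[C@@H](C)COC1=O | intermediate
20 | tetrakis(triethylsilyl) ether (O8, O9, O11, O12) | C=C[C@H](O[Si](C)(C)C(C)(C)C)[C@@]1(C)C=C[C@@H](O[Si](CC)(CC)CC)[C@](O[Si](CC)(CC)CC)(CCl)[C@@H]1[C@H](O[Si](CC)(CC)CC)[C@]1(O[Si](CC)(CC)CC)[C@@H](C)COC1=O | intermediate
21 | lactol, C7 hemiacetal, anomeric mixture | C=C[C@H](O[Si](C)(C)C(C)(C)C)[C@@]1(C)C=C[C@@H](O[Si](CC)(CC)CC)[C@](O[Si](CC)(CC)CC)(CCl)[C@@H]1[C@H](O[Si](CC)(CC)CC)[C@]1(O[Si](CC)(CC)CC)[C@@H](C)COC1O | intermediate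
22 | 3-chloro-1-(trimethylsilyl)prop-1-yne | ClCC#C[Si](C)(C)C | starting material
23 | [3-chloro-1-(trimethylsilyl)propa-1,2-dien-1-yl]zinc bromide (racemic) | ClC=C=C([Zn]Br)[Si](C)(C)C | intermediate
24 | anti-chlorohydrin diol (C6 and C7 as in 29; free 7-OH and 19-OH) | C=C[C@H](O[Si](C)(C)C(C)(C)C)[C@@]1(C)C=C[C@@H](O[Si](CC)(CC)CC)[C@](O[Si](CC)(CC)CC)(CCl)[C@@H]1[C@H](O[Si](CC)(CC)CC)[C@](O[Si](CC)(CC)CC)([C@@H](C)CO)[C@@H](O)[C@H](C#C[Si](C)(C)C)Cl | intermediate
25 | fully protected ring C lactone (C7–O–C19=O) | C=C[C@H](O[Si](C)(C)C(C)(C)C)[C@@]1(C)C=C[C@@H](O[Si](CC)(CC)CC)[C@](O[Si](CC)(CC)CC)(CCl)[C@@H]1[C@H](O[Si](CC)(CC)CC)[C@]1(O[Si](CC)(CC)CC)[C@@H](C)C(=O)O[C@H]1[C@H](C#C[Si](C)(C)C)Cl | intermediate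
26 | pentaol with terminal alkyne | C=C[C@H](O)[C@@]1(C)C=C[C@@H](O)[C@](O)(CCl)[C@@H]1[C@H](O)[C@]1(O)[C@@H](C)C(=O)O[C@H]1[C@H](C#C)Cl | intermediate
27 | triacetate seco-enyne (2-, 9-, 12-OAc; all stereocentres as in 29) | C=C[C@H](OC(C)=O)[C@@]1(C)C=C[C@@H](OC(C)=O)[C@](O)(CCl)[C@@H]1[C@H](OC(C)=O)[C@]1(O)[C@@H](C)C(=O)O[C@H]1[C@H](C#C)Cl | intermediate
28 | triene, C6 bearing a buta-1,3-dien-2-yl group | C=C[C@H](OC(C)=O)[C@@]1(C)C=C[C@@H](OC(C)=O)[C@](O)(CCl)[C@@H]1[C@H](OC(C)=O)[C@]1(O)[C@@H](C)C(=O)O[C@H]1[C@H](C(=C)C=C)Cl | intermediate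
29 | CNP0435497.1, (1S,2S,3Z,6S,7R,8R,9S,10S,11S,12R,17R) | C=C1/C=C\[C@H](OC(C)=O)[C@@]2(C)C=C[C@@H](OC(C)=O)[C@](O)(CCl)[C@@H]2[C@H](OC(C)=O)[C@]2(O)[C@@H](C)C(=O)O[C@H]2[C@H]1Cl | target

Total step count: 20. Longest linear sequence: 18 steps (steps 1–5 and 8–20).

Steps most likely to fail

Step 20. The closure may stall at the open triene or drift into intermolecular oligomerisation, because the C3 vinyl group next to the quaternary C1 and an acetate engages the carbene slowly. E/Z equilibration may also remain incomplete. The fallback sets out from pentaol 26 and comes back at 29. The closure is moved in front of the acetylation, so that a different substrate class, a free allylic alcohol, meets the carbene. The C2 hydroxyl accelerates metathesis of the adjacent vinyl group and is much smaller than the acetate, and hydrogen bonding among the hydroxyls can fold the chain. Under the same ethylene protocol 26 should pass through the pentaol triene F1 to the macrocyclic pentaol F2. Selective acetylation of its three secondary alcohols (Ac2O, pyridine) then gives 29.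

Step 8. Union of a tetrasubstituted enolate with a neopentyl-type aldehyde may suffer from slow addition, retro-aldol reversal, enolisation of the aldehyde or poor facial selectivity at C9. The fallback sets out from aldehyde 7 and hydroxy lactone 10 and comes back at 14. It fixes C9 by hydride delivery instead of by the aldol event.
- Double deprotonation of 10 with LiN(iPr)2 gives the smaller and more reactive alkoxide enolate, which still reacts anti to the C17 methyl. It adds to 7 to give the aldol diol F3 without regard to C9.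
- Dess–Martin periodinane oxidises only the secondary alcohol, to the α-hydroxy ketone F4.
- Zn(BH4)2 then reduces the O8/O9 zinc chelate from the side of the flat C7 carbonyl. This is also the Felkin–Anh face with respect to C10, so it gives the (9S)-diol F5.
- Et3SiOTf and 2,6-lutidine convert F5 into 14.

Step 16. The hindered lactol may open sluggishly, the carbenoid may decompose before it adds, and zinc chelation to O8 may erode the facial selectivity at C7. The fallback sets out from lactol 21 and comes back at 24. It separates C–C bond formation from chloride introduction. The ylide from dimethyl[3-(trimethylsilyl)prop-2-yn-1-yl]sulfonium bromide and KN(SiMe3)2 converts the open aldehyde form of 21 into the trans-alkynyl epoxide F6 (sulfur-ylide epoxidation). LiCl in AcOH then opens the epoxide at the propargylic C6 with inversion, which gives the same anti chlorohydrin 24.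

Further compounds
F1 | step 20 | pentaol triene (C6 bearing a buta-1,3-dien-2-yl group, not isolated) | C=C[C@H](O)[C@@]1(C)C=C[C@@H](O)[C@](O)(CCl)[C@@H]1[C@H](O)[C@]1(O)[C@@H](C)C(=O)O[C@H]1[C@H](C(=C)C=C)Cl
F2 | step 20 | macrocyclic pentaol (tris-deacetyl 29) | C=C1/C=C\[C@H](O)[C@@]2(C)C=C[C@@H](O)[C@](O)(CCl)[C@@H]2[C@H](O)[C@]2(O)[C@@H](C)C(=O)O[C@H]2[C@H]1Cl
F3 | step 8 | aldol diol, C9 epimer mixture | C=C[C@H](O[Si](C)(C)C(C)(C)C)[C@@]1(C)CC=C(O[Si](C(C)C)(C(C)C)C(C)C)C[C@@H]1C(O)[C@]1(O)[C@@H](C)COC1=O
F4 | step 8 | α-hydroxy ketone (C9=O, free 8-OH) | C=C[C@H](O[Si](C)(C)C(C)(C)C)[C@@]1(C)CC=C(O[Si](C(C)C)(C(C)C)C(C)C)C[C@@H]1C(=O)[C@]1(O)[C@@H](C)COC1=O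
F5 | step 8 | (9S)-diol | C=C[C@H](O[Si](C)(C)C(C)(C)C)[C@@]1(C)CC=C(O[Si](C(C)C)(C(C)C)C(C)C)C[C@@H]1[C@H](O)[C@]1(O)[C@@H](C)COC1=O
F6 | step 16 | trans-alkynyl epoxide (C6–C7 oxirane, free 19-OH) | C=C[C@H](O[Si](C)(C)C(C)(C)C)[C@@]1(C)C=C[C@@H](O[Si](CC)(CC)CC)[C@](O[Si](CC)(CC)CC)(CCl)[C@@H]1[C@H](O[Si](CC)(CC)CC)[C@](O[Si](CC)(CC)CC)([C@@H](C)CO)[C@H]2O[C@@H]2C#C[Si](C)(C)C
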